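## Analysis of the target

Tomentodiplacone B is a (2S)-flavanone. Ring A is fused to the oxygen heterocycle ring C, C2 carries a 4-hydroxy-3-methoxyphenyl group (ring B), C5 and C7 carry hydroxyls, and C6 between them carries a (2E,5E)-7-hydroxy-3,7-dimethylocta-2,5-dienyl chain. C2 is the only stereocentre. It is benzylic, bonded to O1 and β to the C4 carbonyl, so base or acid can open ring C by β-elimination and re-close it with loss of configuration. The chain is a skipped diene ending in a tertiary allylic alcohol that ionises easily, and an allyl group flanked by two phenols cyclises to chromans under acid. Hydrogenolysis and strong Brønsted acid are therefore excluded for deprotection. C6 and C8 of a 5,7-dioxygenated chromanone are electronically alike, so late C-alkylation would not be regioselective. The plan rests on the fact that O1 joins C2 to the aromatic carbon C8a: ring C can be closed by making O1–C8a from a C2 alcohol and a ring A bromide, which leaves all four bonds of C2 untouched. Ring A then derives from a mirror-symmetric 2-alkyl-5-bromoresorcinol, so the chain necessarily ends on C6.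

## Retrosynthetic reasoning

Endgame (26 ⇐ 24 ⇐ 23 ⇐ 22). No skeletal bond is cut. The phenols are masked as methoxymethyl ethers in 24, which survive organometallic and basic steps and can be removed without Brønsted acid. The C4 carbonyl is traced back to carbinol 23 and its silyl ether 22: while C4 is sp3, ring C cannot open by β-elimination, so every basic operation precedes the ketone.

Ring C (22 ⇐ 21). The O1–C8a bond is cut. Cutting O1–C2 would demand substitution at, or conjugate addition to, the stereogenic benzylic carbon. Cutting C4–C4a would put a carbonyl β to an aryloxy leaving group before the ring exists. With O1–C8a formed last, C2 in 21 is an ordinary secondary alcohol of fixed configuration and ring A carries bromine at the future C8a. The forward reaction is a palladium-catalysed intramolecular O-arylation with retention. The other benzylic oxygen (future C4) stays silylated in 21, because a free hydroxyl next to the C–Br bond could chelate the metal and donate hydride.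

Fragment union (21 ⇐ 20 ⇐ 10 + 17). The C4–C4a bond is cut, dividing the molecule into ring A with its chain (10) and ring B with its three-carbon arm (17). Forward, 10 is deprotonated beside bromine and the aryl anion adds to aldehyde 17. Trapping the new alkoxide with a silyl group different from the one on the C2 oxygen (20) lets the C2 hydroxyl be freed selectively. The configuration at C4 is irrelevant.

Stereocentre (17 ⇐ 15 ⇐ 14 ⇐ 12 ⇐ 11). The C2–C3 bond is cut by an allylation transform. The aldehyde of 17 is a masked terminal alkene (15), and homoallylic alcohol 14 comes from asymmetric allylboration of protected vanillin 12. This acetate-aldol equivalent sets C2 in one step from aldehyde 11.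

Ring A building block (10 ⇐ 8 + 5; 8 ⇐ 7 ⇐ 6). The bond from the ring carbon (future C6) to C1 of the chain is cut to an aryl nucleophile and allylic bromide 5. The nucleophile is made from iodide 8 by iodine–magnesium exchange, which leaves the bromine alone. Direct deprotonation between the two acetal oxygens is avoided: alkyllithiums would exchange the bromine, and amide bases are drawn to the proton beside bromine. The iodine comes from iodination of 5-bromoresorcinol 6 between its hydroxyls (7).

Side chain (5 ⇐ 4 ⇐ 3 ⇐ 1). The tertiary allylic alcohol and the 5,6-E-alkene are traced to the 6,7-alkene of geranyl acetate 1 by an oxygen ene transform (Schenck reaction), which shifts the double bond and installs the oxygen in one operation. The primary allylic oxygen becomes the bromide.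

## Alternatives that were turned down

Alternative 1: Ring A is built de novo by cutting C5–C6, C7–C8 and C4a–C5. Forward, irradiation of diazo ketone A2 triggers a Wolff rearrangement to a vinylketene. This adds to siloxyalkyne A3 by [2+2] cycloaddition; four-electron ring opening and six-electron ring closure then give phenol A1. In its favour, the benzannulation is highly convergent and fixes the ring A pattern (free 5-OH, silylated 7-O, chain on C6, hydrogen on C8) with no halogenated resorcinol. A1 carries only silyl groups, so its endgame needs fluoride alone; on that point it is stronger than the chosen route, which ends with a Lewis-acid acetal cleavage. Against it, A2 already contains the C2–O1 bond β to a ketone in a dihydropyranone, so enolisation can open the ring and erase C2 during its multi-step preparation and during the heated cascade. The ketene can also add to the chain alkenes of A3 instead of the alkyne. The doubly activated CH2 between alkyne and alkene in A3 is prone to isomerise under the base needed to make an ynol silyl ether. The chosen route spends more steps on protecting groups, but it sets C2 by a reliable allylboration and never places it β to a carbonyl while base or heat is applied.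

Alternative 2: Ring C is cut at C4–C4a. Forward, t-BuLi exchanges the bromine of Weinreb amide A5 and the aryllithium attacks the amide carbonyl (Parham-type cyclisation) to give A4. In its favour, the ketone is delivered directly, with no oxidation and no silyl differentiation at C4, so it is two or three steps shorter after ring formation; on step count it is stronger. Against it, A5 must already hold the aryl ether at the benzylic stereocentre. Making that bond requires substitution with inversion at a secondary benzylic carbon by a hindered ortho-bromophenol, which is prone to ionisation and elimination. It also needs a desymmetrised phloroglucinol in place of symmetric 10. In the key step the amide α-protons sit next to a β-aryloxy leaving group, so proton transfer to the aryllithium followed by β-elimination would destroy the stereocentre. The chosen route forms the aryl ether last, by a process that does not touch the C2–O bond, at a stage without any carbonyl.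

Alternative 3: Ring A is cut at C4a–C5 and traced to a keto ester arm. Forward, LiN(SiMe3)2 turns A7 into a dianion whose pyranone C5 acylates the ester carbon; enolisation then aromatises ring A to give A6. In its favour, ring A arrives with both phenols free and the chain placed by its position on the keto ester, without halogen, catalyst or ring A protecting groups, and the endgame is fluoride only; on protecting-group economy it is stronger. Against it, the ring is formed with excess strong base on a 2-aryl-dihydropyranone and then on a flavanone phenoxide. Both can open ring C by β-elimination of the ring oxygen and lose C2. Deprotonation at C3 and O-acylation compete with the desired C-acylation, and A7 is itself laborious to assemble. The chosen route keeps all strongly basic steps away from any carbonyl-bearing ring C, at the price of three acetal groups.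

Key step: step 13

Assumption: the aryllithium addition in step 11 is not expected to be diastereoselective. The carbon that becomes C4 is therefore carried as both epimers in 19 to 23 and left undefined in their SMILES; it becomes the carbonyl carbon in step 15. Flavanone numbering (C2, C4, C8a) is used for the open-chain compounds as well.

## Steps

Step 1
Reactants: 1 geranyl acetate
Product: 3 (2E,5E)-3,7-dimethylocta-2,5-diene-1,7-diol, via tertiary hydroperoxide 2 (not isolated)
Conditions: O2, hν (visible), tetraphenylporphyrin (cat.), CH2Cl2, 0 °C; concentrate; LiAlH4, THF, 0 °C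
Reagents that add atoms: dioxygen, O=O
Why: Schenck ene reaction of singlet oxygen at the electron-richer 6,7-alkene (the 2,3-alkene is deactivated by the allylic acetoxy group); hydrogen abstraction from C5 gives the tertiary hydroperoxide with a new E-alkene, and LiAlH4 reduces both the O–O bond and the acetate. The regioisomeric secondary hydroperoxide from abstraction at the cis methyl group is expected alongside, and its diol is removed by chromatography.

Step 2
Reactants: 3 (2E,5E)-3,7-dimethylocta-2,5-diene-1,7-diol
Product: 4 (3E,6E)-8-bromo-2,6-dimethylocta-3,6-dien-2-ol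
Conditions: CBr4, PPh3, CH2Cl2, −20 → 0 °C
Reagents that add atoms: carbon tetrabromide, BrC(Br)(Br)Br
Why: Appel reaction; the primary allylic hydroxyl forms the alkoxyphosphonium salt much faster than the hindered tertiary one, and bromide displaces it at the primary carbon without allylic transposition, so both E-alkenes are kept.

Step 3
Reactants: 4 (3E,6E)-8-bromo-2,6-dimethylocta-3,6-dien-2-ol
Product: 5 {[(3E,6E)-8-bromo-2,6-dimethylocta-3,6-dien-2-yl]oxy}triethylsilane
Conditions: Et3SiOTf, 2,6-lutidine, CH2Cl2, −78 °C
Reagents that add atoms: triethylsilyl trifluoromethanesulfonate, CC[Si](CC)(CC)OS(=O)(=O)C(F)(F)F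
Why: Silylation of a tertiary alcohol with a silyl triflate and a hindered pyridine base, which does not alkylate at the allylic bromide at low temperature; the ether removes the acidic proton before the organometallic steps.

Step 4
Reactants: 6 5-bromoresorcinol
Product: 7 5-bromo-2-iodobenzene-1,3-diol
Conditions: I2, NaHCO3, H2O/THF, 0 °C
Reagents that add atoms: iodine, II
Why: Electrophilic iodination of the resorcinol anion in aqueous hydrogencarbonate goes kinetically to the carbon between the two hydroxyls, as for resorcinol itself; in 6 the other two ring carbons are additionally flanked by bromine. Short reaction time and prompt work-up limit di-iodination and acid-promoted iodine migration.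

Step 5
Reactants: 7 5-bromo-2-iodobenzene-1,3-diol
Product: 8 5-bromo-2-iodo-1,3-bis(methoxymethoxy)benzene
Conditions: MOMCl, i-Pr2NEt, CH2Cl2, 0 °C → rt
Reagents that add atoms: chloromethyl methyl ether, COCCl
Why: O-Alkylation of both phenols with an α-chloro ether under amine base (acetal protection).

Step 6
Reactants: 8 5-bromo-2-iodo-1,3-bis(methoxymethoxy)benzene; 5 {[(3E,6E)-8-bromo-2,6-dimethylocta-3,6-dien-2-yl]oxy}triethylsilane
Product: 10 5-bromo-2-[(2E,5E)-3,7-dimethyl-7-(triethylsilyloxy)octa-2,5-dien-1-yl]-1,3-bis(methoxymethoxy)benzene, via arylmagnesium chloride 9 (not isolated)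
Conditions: i-PrMgCl·LiCl, THF, −20 → 0 °C; then Li2CuCl4 (5 mol %), 5, −20 → 0 °C
Reagents that add atoms: none
Why: Iodine–magnesium exchange is far faster at the C–I bond flanked by two chelating acetal oxygens than at the C–Br bond, so 9 forms with bromine intact and para to magnesium. Copper-catalysed allylic substitution by the hindered aryl Grignard reagent at the primary terminus of 5 (SN2 mode) gives the linear product with the E-alkene unchanged.

Step 7
Reactants: 11 vanillin
Product: 12 3-methoxy-4-(methoxymethoxy)benzaldehyde
Conditions: MOMCl, i-Pr2NEt, CH2Cl2, 0 °C → rt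
Reagents that add atoms: chloromethyl methyl ether, COCCl
Why: Acetal protection of the phenol, as in step 5.

Step 8
Reactants: 12 3-methoxy-4-(methoxymethoxy)benzaldehyde
Product: 14 (S)-1-[3-methoxy-4-(methoxymethoxy)phenyl]but-3-en-1-ol, via O-borinate 13 (not isolated)
Conditions: (−)-Ipc2B(allyl) (from (+)-α-pinene), Et2O, −78 °C; then NaOH, H2O2, 0 °C → rt
Reagents that add atoms: (−)-B-allyldiisopinocampheylborane, C=CCB([C@@H]1C[C@@H]2C[C@H]([C@H]1C)C2(C)C)[C@@H]1C[C@@H]2C[C@H]([C@H]1C)C2(C)C
Why: Brown allylation; the allylborane transfers allyl through a chair six-membered transition state to the Si face of the aldehyde, which for an aryl aldehyde gives the (S)-carbinol, and oxidative work-up releases it from borinate 13. This sets the only stereocentre of the target (future C2).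

Step 9
Reactants: 14 (S)-1-[3-methoxy-4-(methoxymethoxy)phenyl]but-3-en-1-ol
Product: 15 (S)-triethyl({1-[3-methoxy-4-(methoxymethoxy)phenyl]but-3-en-1-yl}oxy)silane
Conditions: Et3SiCl, imidazole, DMF, 0 °C → rt
Reagents that add atoms: chlorotriethylsilane, CC[Si](CC)(CC)Cl
Why: Standard silylation of a secondary alcohol; the triethylsilyl group is chosen because it can later be removed in the presence of a tert-butyldimethylsilyl ether.

Step 10
Reactants: 15 (S)-triethyl({1-[3-methoxy-4-(methoxymethoxy)phenyl]but-3-en-1-yl}oxy)silane
Product: 17 (S)-3-[3-methoxy-4-(methoxymethoxy)phenyl]-3-(triethylsilyloxy)propanal, via ozonide 16 (not isolated)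
Conditions: O3, CH2Cl2, −78 °C; then PPh3, −78 °C → rt
Reagents that add atoms: ozone, [O-][O+]=O
Why: Ozonolysis of the terminal alkene, which reacts with ozone far faster than the dialkoxyarene at −78 °C, followed by reductive cleavage of ozonide 16; the stereocentre is not involved. The aldehyde is used without delay.

Step 11
Reactants: 10 5-bromo-2-[(2E,5E)-3,7-dimethyl-7-(triethylsilyloxy)octa-2,5-dien-1-yl]-1,3-bis(methoxymethoxy)benzene; 17 (S)-3-[3-methoxy-4-(methoxymethoxy)phenyl]-3-(triethylsilyloxy)propanal
Product: 20 (1RS,3S)-1-{6-bromo-3-[(2E,5E)-3,7-dimethyl-7-(triethylsilyloxy)octa-2,5-dien-1-yl]-2,4-bis(methoxymethoxy)phenyl}-1-(tert-butyldimethylsilyloxy)-3-[3-methoxy-4-(methoxymethoxy)phenyl]-3-(triethylsilyloxy)propane, via aryllithium 18 (not isolated), via lithium alkoxide 19 (not isolated)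
Conditions: lithium 2,2,6,6-tetramethylpiperidide, THF, −78 °C; 17, −78 °C; then t-BuMe2SiOTf, −78 → 0 °C
Reagents that add atoms: tert-butyldimethylsilyl trifluoromethanesulfonate, CC(C)(C)[Si](C)(C)OS(=O)(=O)C(F)(F)F
Why: Directed ortho-metalation with a lithium amide (no bromine–lithium exchange) removes one of the two equivalent ring protons of 10, each acidified by the adjacent bromine and the adjacent acetal oxygen; 18 is held at −78 °C, where loss of LiBr is slow. 1,2-Addition to 17 forms the C4–C4a bond and alkoxide 19 is silylated in the same flask, which differentiates the two benzylic oxygens. No facial control is expected or needed at the new carbinol carbon.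

Step 12
Reactants: 20 doubly triethylsilylated C4 tert-butyldimethylsilyl ether from step 11
Product: 21 (1S,3RS)-3-{6-bromo-3-[(2E,5E)-7-hydroxy-3,7-dimethylocta-2,5-dien-1-yl]-2,4-bis(methoxymethoxy)phenyl}-3-(tert-butyldimethylsilyloxy)-1-[3-methoxy-4-(methoxymethoxy)phenyl]propan-1-ol
Conditions: HF·pyridine, pyridine, THF, 0 °C → rt
Reagents that add atoms: none
Why: Buffered fluoride cleaves the two triethylsilyl ethers much faster than the hindered secondary tert-butyldimethylsilyl ether next to the ortho,ortho'-disubstituted ring, freeing the (S)-C2 hydroxyl and the tertiary alcohol. The buffered medium avoids ionisation of the electron-rich benzylic C4–O bond and of the acetals.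

Step 13
Reactants: 21 bromo alcohol with the C4 oxygen silylated
Product: 22 (2S,4RS)-4-(tert-butyldimethylsilyloxy)-6-[(2E,5E)-7-hydroxy-3,7-dimethylocta-2,5-dien-1-yl]-2-[3-methoxy-4-(methoxymethoxy)phenyl]-5,7-bis(methoxymethoxy)chromane
Conditions: Pd(OAc)2 (5 mol %), 2-(di-tert-butylphosphino)-1,1'-binaphthyl (6 mol %), Cs2CO3, toluene, 70 °C
Reagents that add atoms: none
Why: Pd(OAc)2 is reduced in the flask by the phosphine to zerovalent palladium, which inserts into the C8a–Br bond; the free (S)-hydroxyl on C2 then binds, is deprotonated by Cs2CO3 and gives a seven-membered aryl alkoxide complex of divalent palladium, from which C–O reductive elimination forms O1–C8a and returns zerovalent palladium. The closest known reaction type is the palladium-catalysed intramolecular etherification of aryl bromides with secondary alcohols that gives chromans (Buchwald–Hartwig C–O coupling). Ring C, the only ring formed, is closed as a six-membered benzo-fused ether by transfer of the tethered oxygen to the palladium-bound aryl carbon. No stereocentre is created: the C2–O bond is never broken, so the S configuration from step 8 is carried over, and no carbonyl is present through which ring C could reopen. The step needs chemoselectivity for the C2 hydroxyl and preference for reductive elimination over β-hydride elimination. The first is secured in the substrate: the C4 oxygen, which could only form a five-membered chelate and act as a hydride donor that reduces off the bromide, is a silyl ether, and the tertiary chain hydroxyl is remote, hindered and has no hydrogen on its carbinol carbon. The second is secured by the bulky, electron-rich di-tert-butylphosphine, which accelerates C–O reductive elimination from the alkoxide complex. Both C4 epimers of 21 should cyclise.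

Step 14
Reactants: 22 C4-silylated flavan from step 13
Product: 23 (2S,4RS)-6-[(2E,5E)-7-hydroxy-3,7-dimethylocta-2,5-dien-1-yl]-2-[3-methoxy-4-(methoxymethoxy)phenyl]-5,7-bis(methoxymethoxy)chroman-4-ol
Conditions: Bu4NF, THF, 0 °C → rt
Reagents that add atoms: none
Why: Fluoride cleavage of the remaining silyl ether under basic, non-ionising conditions, which the acid-labile electron-rich benzylic alcohol and the acetals tolerate.

Step 15
Reactants: 23 flavan-4-ol tris(methoxymethyl) ether
Product: 24 (2S)-6-[(2E,5E)-7-hydroxy-3,7-dimethylocta-2,5-dien-1-yl]-2-[3-methoxy-4-(methoxymethoxy)phenyl]-5,7-bis(methoxymethoxy)chroman-4-one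
Conditions: Dess–Martin periodinane, NaHCO3, CH2Cl2, 0 °C → rt
Reagents that add atoms: none
Why: Dess–Martin oxidation of the secondary benzylic alcohol; both C4 epimers converge on one ketone, the tertiary alcohol cannot be oxidised, and the buffered, near-neutral medium does not enolise C3, so C2 is preserved.

Step 16
Reactants: 24 flavanone tris(methoxymethyl) ether
Product: 26 Tomentodiplacone B, via tetrakis(trimethylsilyl) ether 25 (not isolated)
Conditions: Me3SiOTf, 2,2'-bipyridyl, CH2Cl2, 0 °C; then H2O, rt
Reagents that add atoms: none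
Why: Trimethylsilyl triflate complexed by 2,2'-bipyridyl converts aryl methoxymethyl ethers into aryl trimethylsilyl ethers through N-(methoxymethyl)bipyridinium salts without Brønsted acid; the tertiary alcohol is silylated in passing and water hydrolyses all four Si–O bonds of 25. The non-protic medium is chosen to spare the tertiary allylic alcohol, to avoid cyclisation of the allyl group onto a phenol and to leave the flavanone stereocentre alone.

## Compound list

1 | geranyl acetate | CC(C)=CCC/C(C)=C/COC(C)=O | starting material
2 | (2E,5E)-7-hydroperoxy-3,7-dimethylocta-2,5-dien-1-yl acetate (not isolated) | CC(=O)OC/C=C(\C)C/C=C/C(C)(C)OO | intermediate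
3 | (2E,5E)-3,7-dimethylocta-2,5-diene-1,7-diol | OC/C=C(\C)C/C=C/C(C)(C)O | intermediate
4 | (3E,6E)-8-bromo-2,6-dimethylocta-3,6-dien-2-ol | BrC/C=C(\C)C/C=C/C(C)(C)O | intermediate
5 | {[(3E,6E)-8-bromo-2,6-dimethylocta-3,6-dien-2-yl]oxy}triethylsilane | BrC/C=C(\C)C/C=C/C(C)(C)O[Si](CC)(CC)CC | intermediate
6 | 5-bromoresorcinol | Oc1cc(O)cc(Br)c1 | starting material
7 | 5-bromo-2-iodobenzene-1,3-diol | Oc1cc(Br)cc(O)c1I | intermediate
8 | 5-bromo-2-iodo-1,3-bis(methoxymethoxy)benzene | COCOc1cc(Br)cc(OCOC)c1I | intermediate
9 | [4-bromo-2,6-bis(methoxymethoxy)phenyl]magnesium chloride (not isolated) | COCOc1cc(Br)cc(OCOC)c1[Mg]Cl | intermediate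
10 | 5-bromo-2-[(2E,5E)-3,7-dimethyl-7-(triethylsilyloxy)octa-2,5-dien-1-yl]-1,3-bis(methoxymethoxy)benzene | COCOc1cc(Br)cc(OCOC)c1C/C=C(\C)C/C=C/C(C)(C)O[Si](CC)(CC)CC | intermediate
11 | vanillin | COc1cc(C=O)ccc1O | starting material
12 | 3-methoxy-4-(methoxymethoxy)benzaldehyde | COc1cc(C=O)ccc1OCOC | intermediate
13 | (S)-1-[3-methoxy-4-(methoxymethoxy)phenyl]but-3-en-1-yl diisopinocampheylborinate (not isolated) | COc1cc([C@H](CC=C)OB([C@@H]2C[C@@H]3C[C@H]([C@H]2C)C3(C)C)[C@@H]2C[C@@H]3C[C@H]([C@H]2C)C3(C)C)ccc1OCOC | intermediate
14 | (S)-1-[3-methoxy-4-(methoxymethoxy)phenyl]but-3-en-1-ol | COc1cc([C@@H](O)CC=C)ccc1OCOC | intermediate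
15 | (S)-triethyl({1-[3-methoxy-4-(methoxymethoxy)phenyl]but-3-en-1-yl}oxy)silane | COc1cc([C@@H](O[Si](CC)(CC)CC)CC=C)ccc1OCOC | intermediate
16 | 3-{(S)-2-[3-methoxy-4-(methoxymethoxy)phenyl]-2-(triethylsilyloxy)ethyl}-1,2,4-trioxolane (not isolated) | COc1cc([C@@H](O[Si](CC)(CC)CC)CC2OCOO2)ccc1OCOC | intermediate
17 | (S)-3-[3-methoxy-4-(methoxymethoxy)phenyl]-3-(triethylsilyloxy)propanal | COc1cc([C@@H](O[Si](CC)(CC)CC)CC=O)ccc1OCOC | intermediate
18 | {6-bromo-3-[(2E,5E)-3,7-dimethyl-7-(triethylsilyloxy)octa-2,5-dien-1-yl]-2,4-bis(methoxymethoxy)phenyl}lithium (not isolated) | COCOc1cc(Br)c([Li])c(OCOC)c1C/C=C(\C)C/C=C/C(C)(C)O[Si](CC)(CC)CC | intermediate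
19 | lithium alkoxide of the adduct of 18 and 17, S at C2, both C4 epimers (not isolated) | COc1cc([C@@H](O[Si](CC)(CC)CC)CC(O[Li])c2c(Br)cc(OCOC)c(C/C=C(\C)C/C=C/C(C)(C)O[Si](CC)(CC)CC)c2OCOC)ccc1OCOC | intermediate
20 | (1RS,3S)-1-{6-bromo-3-[(2E,5E)-3,7-dimethyl-7-(triethylsilyloxy)octa-2,5-dien-1-yl]-2,4-bis(methoxymethoxy)phenyl}-1-(tert-butyldimethylsilyloxy)-3-[3-methoxy-4-(methoxymethoxy)phenyl]-3-(triethylsilyloxy)propane | COc1cc([C@@H](O[Si](CC)(CC)CC)CC(O[Si](C)(C)C(C)(C)C)c2c(Br)cc(OCOC)c(C/C=C(\C)C/C=C/C(C)(C)O[Si](CC)(CC)CC)c2OCOC)ccc1OCOC | intermediate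
21 | (1S,3RS)-3-{6-bromo-3-[(2E,5E)-7-hydroxy-3,7-dimethylocta-2,5-dien-1-yl]-2,4-bis(methoxymethoxy)phenyl}-3-(tert-butyldimethylsilyloxy)-1-[3-methoxy-4-(methoxymethoxy)phenyl]propan-1-ol | COc1cc([C@@H](O)CC(O[Si](C)(C)C(C)(C)C)c2c(Br)cc(OCOC)c(C/C=C(\C)C/C=C/C(C)(C)O)c2OCOC)ccc1OCOC | intermediate
22 | (2S,4RS)-4-(tert-butyldimethylsilyloxy)-6-[(2E,5E)-7-hydroxy-3,7-dimethylocta-2,5-dien-1-yl]-2-[3-methoxy-4-(methoxymethoxy)phenyl]-5,7-bis(methoxymethoxy)chromane | COc1cc([C@@H]2CC(O[Si](C)(C)C(C)(C)C)c3c(cc(OCOC)c(C/C=C(\C)C/C=C/C(C)(C)O)c3OCOC)O2)ccc1OCOC | intermediate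
23 | (2S,4RS)-6-[(2E,5E)-7-hydroxy-3,7-dimethylocta-2,5-dien-1-yl]-2-[3-methoxy-4-(methoxymethoxy)phenyl]-5,7-bis(methoxymethoxy)chroman-4-ol | COc1cc([C@@H]2CC(O)c3c(cc(OCOC)c(C/C=C(\C)C/C=C/C(C)(C)O)c3OCOC)O2)ccc1OCOC | intermediate
24 | (2S)-6-[(2E,5E)-7-hydroxy-3,7-dimethylocta-2,5-dien-1-yl]-2-[3-methoxy-4-(methoxymethoxy)phenyl]-5,7-bis(methoxymethoxy)chroman-4-one | COc1cc([C@@H]2CC(=O)c3c(cc(OCOC)c(C/C=C(\C)C/C=C/C(C)(C)O)c3OCOC)O2)ccc1OCOC | intermediate
25 | tetrakis(trimethylsilyl) ether of Tomentodiplacone B (not isolated) | COc1cc([C@@H]2CC(=O)c3c(cc(O[Si](C)(C)C)c(C/C=C(\C)C/C=C/C(C)(C)O[Si](C)(C)C)c3O[Si](C)(C)C)O2)ccc1O[Si](C)(C)C | intermediate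
26 | Tomentodiplacone B | COc1cc([C@@H]2CC(=O)c3c(cc(O)c(C/C=C(\C)C/C=C/C(C)(C)O)c3O)O2)ccc1O | target

## Step count and least certain steps

Total step count: 16. Longest linear sequence: 10 steps (steps 1, 2, 3, 6, 11, 12, 13, 14, 15, 16).

Step 13 (key step). The most likely failure is β-hydride elimination from the seven-membered palladium alkoxide outrunning C–O reductive elimination, because the alkoxide is secondary and benzylic; this would oxidise the carbinol and reduce off the bromide. A second risk is base-induced migration of the silyl group from the C4 oxygen to the C2 oxygen, which would expose the wrong hydroxyl. Fallback: a metal-free aryne cyclisation that sets out from 21 and comes back at 22. Excess lithium 2,2,6,6-tetramethylpiperidide in THF at −78 °C deprotonates both hydroxyls and the ring proton between bromine and the C7 acetal oxygen. Warming expels LiBr to give the aryne dilithium alkoxide F1 (not isolated). Its C2 alkoxide adds to C8a, the aryne carbon it can reach in a six-membered ring and the one that leaves the aryl anion beside the C7 oxygen; protonation gives 22.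

Step 11. The hindered, basic aryllithium may take a proton from the enolisable aldehyde, which then loses silanolate by β-elimination, and the ortho-bromo aryllithium may decay by loss of LiBr if it warms. Fallback: the polarity of the union is reversed and the stereocentre is set by reduction; it sets out from 10 and comes back at 21. 10 is metalated as before and quenched with DMF, a non-enolisable electrophile, to give 6-bromo-3-[(2E,5E)-3,7-dimethyl-7-(triethylsilyloxy)octa-2,5-dien-1-yl]-2,4-bis(methoxymethoxy)benzaldehyde F2. 1-[3-Methoxy-4-(methoxymethoxy)phenyl]ethanone F3 is made from commercial 4'-hydroxy-3'-methoxyacetophenone with MOMCl and i-Pr2NEt. Its lithium enolate (LiN(i-Pr)2, THF, −78 °C) adds to F2 to give the racemic β-hydroxy ketone F4, which t-BuMe2SiOTf and 2,6-lutidine convert into the silyl ether F5. Corey–Bakshi–Shibata reduction of the aryl ketone with the (R)-configured B-methyl oxazaborolidine and BH3·SMe2 gives the (S)-alcohol F6 under reagent control. HF·pyridine then removes the tertiary triethylsilyl group to give 21. Steps 8 to 10 are not needed on this path.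

Step 4. Iodination may also occur beside bromine or twice, and iodine may migrate under acid during work-up; the position of iodine must be proven, since every later step depends on it. Fallback: carbamate-directed metalation, which sets out from 6 and comes back at 7. Diethylcarbamoyl chloride and K2CO3 in MeCN give 5-bromo-1,3-phenylene bis(diethylcarbamate) F7. LiN(i-Pr)2 in THF at −78 °C, an amide base that does not exchange bromine, deprotonates the carbon flanked by the two strongly directing carbamates, and I2 gives 5-bromo-2-iodo-1,3-phenylene bis(diethylcarbamate) F8. Hydrolysis with NaOH in aqueous ethanol at reflux returns 7.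

Step 16. The silyl triflate may ionise the tertiary allylic C–O bond, leading to elimination or capture by a neighbouring oxygen, or trigger addition of a phenol oxygen to the trisubstituted alkene. Fallback: the tertiary oxygen is shielded by a bulky silyl group during acetal cleavage; it sets out from 24 and comes back at 26. t-BuMe2SiOTf and 2,6-lutidine at −78 °C give the tertiary silyl ether F9. The same acetal cleavage gives the triphenol F10, whose hindered silyl ether resists O-silylation and ionisation. HF·pyridine in THF/pyridine then removes the silyl group to give 26.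

## Further compounds

F1 | step 13 | aryne (8,8a-didehydro) form of 21 as its dilithium alkoxide, not isolated | COc1cc([C@@H](O[Li])CC(O[Si](C)(C)C(C)(C)C)C2=C(OCOC)C(C/C=C(\C)C/C=C/C(C)(C)O[Li])=C(OCOC)C#C2)ccc1OCOC
F2 | step 11 | 6-bromo-3-[(2E,5E)-3,7-dimethyl-7-(triethylsilyloxy)octa-2,5-dien-1-yl]-2,4-bis(methoxymethoxy)benzaldehyde | O=Cc1c(Br)cc(OCOC)c(C/C=C(\C)C/C=C/C(C)(C)O[Si](CC)(CC)CC)c1OCOC
F3 | step 11 | 1-[3-methoxy-4-(methoxymethoxy)phenyl]ethanone | CC(=O)c1ccc(OCOC)c(OC)c1
F4 | step 11 | racemic 3-{6-bromo-3-[(2E,5E)-3,7-dimethyl-7-(triethylsilyloxy)octa-2,5-dien-1-yl]-2,4-bis(methoxymethoxy)phenyl}-3-hydroxy-1-[3-methoxy-4-(methoxymethoxy)phenyl]propan-1-one | COc1cc(C(=O)CC(O)c2c(Br)cc(OCOC)c(C/C=C(\C)C/C=C/C(C)(C)O[Si](CC)(CC)CC)c2OCOC)ccc1OCOC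
F5 | step 11 | racemic 3-{6-bromo-3-[(2E,5E)-3,7-dimethyl-7-(triethylsilyloxy)octa-2,5-dien-1-yl]-2,4-bis(methoxymethoxy)phenyl}-3-(tert-butyldimethylsilyloxy)-1-[3-methoxy-4-(methoxymethoxy)phenyl]propan-1-one | COc1cc(C(=O)CC(O[Si](C)(C)C(C)(C)C)c2c(Br)cc(OCOC)c(C/C=C(\C)C/C=C/C(C)(C)O[Si](CC)(CC)CC)c2OCOC)ccc1OCOC
F6 | step 11 | (1S,3RS)-3-{6-bromo-3-[(2E,5E)-3,7-dimethyl-7-(triethylsilyloxy)octa-2,5-dien-1-yl]-2,4-bis(methoxymethoxy)phenyl}-3-(tert-butyldimethylsilyloxy)-1-[3-methoxy-4-(methoxymethoxy)phenyl]propan-1-ol | COc1cc([C@@H](O)CC(O[Si](C)(C)C(C)(C)C)c2c(Br)cc(OCOC)c(C/C=C(\C)C/C=C/C(C)(C)O[Si](CC)(CC)CC)c2OCOC)ccc1OCOC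
F7 | step 4 | 5-bromo-1,3-phenylene bis(diethylcarbamate) | CCN(CC)C(=O)Oc1cc(Br)cc(OC(=O)N(CC)CC)c1
F8 | step 4 | 5-bromo-2-iodo-1,3-phenylene bis(diethylcarbamate) | CCN(CC)C(=O)Oc1cc(Br)cc(OC(=O)N(CC)CC)c1I
F9 | step 16 | (2S)-6-[(2E,5E)-7-(tert-butyldimethylsilyloxy)-3,7-dimethylocta-2,5-dien-1-yl]-2-[3-methoxy-4-(methoxymethoxy)phenyl]-5,7-bis(methoxymethoxy)chroman-4-one | COc1cc([C@@H]2CC(=O)c3c(cc(OCOC)c(C/C=C(\C)C/C=C/C(C)(C)O[Si](C)(C)C(C)(C)C)c3OCOC)O2)ccc1OCOC
F10 | step 16 | Tomentodiplacone B tertiary tert-butyldimethylsilyl ether | COc1cc([C@@H]2CC(=O)c3c(cc(O)c(C/C=C(\C)C/C=C/C(C)(C)O[Si](C)(C)C(C)(C)C)c3O)O2)ccc1O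
A1 | alternative 1 | Tomentodiplacone B with free C5 hydroxyl, C7 triisopropylsilyl ether, chain triethylsilyl ether and ring B tert-butyldimethylsilyl ether | COc1cc([C@@H]2CC(=O)c3c(cc(O[Si](C(C)C)(C(C)C)C(C)C)c(C/C=C(\C)C/C=C/C(C)(C)O[Si](CC)(CC)CC)c3O)O2)ccc1O[Si](C)(C)C(C)(C)C
A2 | alternative 1 | (S)-2-[4-(tert-butyldimethylsilyloxy)-3-methoxyphenyl]-6-(2-diazoacetyl)-2,3-dihydro-4H-pyran-4-one | COc1cc([C@@H]2CC(=O)C=C(C(=O)C=[N+]=[N-])O2)ccc1O[Si](C)(C)C(C)(C)C
A3 | alternative 1 | {[(4E,7E)-5,9-dimethyl-9-(triethylsilyloxy)deca-4,7-dien-1-yn-1-yl]oxy}triisopropylsilane | CC(C)[Si](OC#CC/C=C(\C)C/C=C/C(C)(C)O[Si](CC)(CC)CC)(C(C)C)C(C)C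
A4 | alternative 2 | tris(methoxymethyl) ether and chain triethylsilyl ether of Tomentodiplacone B | COc1cc([C@@H]2CC(=O)c3c(cc(OCOC)c(C/C=C(\C)C/C=C/C(C)(C)O[Si](CC)(CC)CC)c3OCOC)O2)ccc1OCOC
A5 | alternative 2 | (S)-3-{2-bromo-4-[(2E,5E)-3,7-dimethyl-7-(triethylsilyloxy)octa-2,5-dien-1-yl]-3,5-bis(methoxymethoxy)phenoxy}-N-methoxy-3-[3-methoxy-4-(methoxymethoxy)phenyl]-N-methylpropanamide | COc1cc([C@H](CC(=O)N(C)OC)Oc2cc(OCOC)c(C/C=C(\C)C/C=C/C(C)(C)O[Si](CC)(CC)CC)c(OCOC)c2Br)ccc1OCOC
A6 | alternative 3 | Tomentodiplacone B as its ring B tert-butyldimethylsilyl ether and chain triethylsilyl ether | COc1cc([C@@H]2CC(=O)c3c(cc(O)c(C/C=C(\C)C/C=C/C(C)(C)O[Si](CC)(CC)CC)c3O)O2)ccc1O[Si](C)(C)C(C)(C)C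
A7 | alternative 3 | methyl 4-{(S)-2-[4-(tert-butyldimethylsilyloxy)-3-methoxyphenyl]-4-oxo-3,4-dihydro-2H-pyran-6-yl}-2-[(2E,5E)-3,7-dimethyl-7-(triethylsilyloxy)octa-2,5-dien-1-yl]-3-oxobutanoate, both epimers at the ester α-carbon | COc1cc([C@@H]2CC(=O)C=C(CC(=O)C(C/C=C(\C)C/C=C/C(C)(C)O[Si](CC)(CC)CC)C(=O)OC)O2)ccc1O[Si](C)(C)C(C)(C)C
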